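In a one-step world substrate turns straight into target, and target climbs from the first moment towards the charge and stays there. These flasks did otherwise.

| flask | substrate | time |
|---|---|---|
| south-west | 0.800 M |  |
| north-east | 0.320 M |  |
| west | 0.400 M |  |
| south | 0.800 M | 19 h |

| run | time / h | [target] / M |
|---|---|---|
| south-west run | 0.39 | 0.0040 |
| south-west run | 0.66 | 0.0102 |
| south-west run | 1.1 | 0.0268 |
| south-west run | 1.9 | 0.0584 |
| south-west run | 3.3 | 0.1132 |
| south-west run | 5.7 | 0.1944 |
| south-west run | 9.7 | 0.2440 |
| north-east run | 0.39 | 0.0061 |
| north-east run | 0.66 | 0.0064 |
| north-east run | 1.1 | 0.0051 |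
| north-east run | 1.9 | 0.0266 |
| north-east run | 3.3 | 0.0557 |
| north-east run | 5.7 | 0.0906 |
| north-east run | 9.7 | 0.1174 |
| west run | 0.39 | 0.0026 |
| west run | 0.66 | 0.0029 |
| west run | 1.1 | 0.0141 |
| west run | 1.9 | 0.0279 |
| west run | 3.3 | 0.0643 |
| west run | 5.7 | 0.1086 |
| west run | 9.7 | 0.1426 |

(scatter of a reading: 0.002 M)

- reaction order in [substrate] at the outset, round the charge of the south-west run, defined at two percent of the substrate turned into target (one fixed amount of target, the same in the runs compared)
- target in the south run at 19 h, as a share of the substrate charged

The south-west run began late: I drew a line through its readings at 1.1 h and 1.9 h back to zero target and found a lag of 0.422 h, so I supposed a stage between substrate and target. Its slope was 0.0338 M h⁻¹ between 3.3 h and 5.7 h, but 0.0124 M h⁻¹ afterwards, less than before. Continued in a straight line, the slope reached zero at 9.55 h, beside the last reading, where target stood at 30.5% of the charge. I assumed this was a peak, with target itself being consumed; the readings end there, so it remained an assumption.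

I then solved both ends. For two consecutive first-order steps with a like constant k, target early grows in proportion to time, and late it dies as exp(-kt). The product kt·exp(-kt) joins these ends and peaks at time 1/k. The span from lag to peak was 9.13 h, and I called its reciprocal, 0.110 h⁻¹, the chain constant. With x as the time after the lag multiplied by this constant, target is its peak share times x·exp(1-x). For the south run, charged like the south-west run, 19 h gives x = 2.03, a factor of 0.723, and so 22.0%. I reckoned no order of my own.

The forecast gave an order of 0.8 (0.55 to 1.05) and 34.5% (31% to 41%), higher than my share, saying of the fall-off: “This looks like catalyst death or an approach to equilibrium”.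

The flask gave an order of 0.57 and 24.1%.

    substrate → intermediate (0.5580 h⁻¹)
    intermediate → target (0.1328 h⁻¹)
    target → decomposed product (0.09072 h⁻¹)
    2 substrate → homo dimer (0.3078 L mol⁻¹ h⁻¹)

The step from target to decomposed product is the main reason for the low share: the south run without it reached 64.4%, not 24.1%. My chain constant, 0.110 h⁻¹, read from the south-west run, had given 22.0% for the south run against the 24.1% found. It is lower than the constant of the step forming target, 0.133 h⁻¹, and higher than that of the step consuming target, 0.0907 h⁻¹.

The data were computed for substances that don't exist, noise included.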